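**Retrosynthetic overview**
- The target comes from its C-2 epimeric epoxy alcohol by a last C–O bond formation with inversion (Mitsunobu acetoxylation).
- That erythro epoxy alcohol comes from a ten-membered (E)-allylic alcohol by the key step, a hydroxyl-directed Ti/D-tartrate epoxidation that forges both oxirane C–O bonds (second ring).
- The ten-membered carbocycle (first ring) is closed at the carbinol–alkenyl bond of an iodo aldehyde by a ligand-controlled Ni/Cr coupling (new).
- The iodo aldehyde comes from an E-selective Wittig reaction of a chiral lactol with a stabilised ylide that already carries the (R)-2-methylbutanoate and the (E)-vinyl iodide, followed by oxidation.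
- The lactol comes from a Rh-catalysed asymmetric 1,4-addition of an isopropenyl group to 5,6-dihydro-2H-pyran-2-one; the ylide comes from 4-bromobut-1-yne, formaldehyde, the acid and Ph3P=CHCO2Me.

Assumption: (2R)-2-methylbutanoic acid is bought as the single enantiomer; in the bicyclic names the quaternary oxirane carbon is C-1.

Step 1
Reactants: 1 5,6-dihydro-2H-pyran-2-one; 2 potassium trifluoro(prop-1-en-2-yl)borate
Product: 3 (4R)-4-(prop-1-en-2-yl)oxan-2-one
Conditions: [Rh(cod)2]BF4 (3 mol %), (R)-BINAP (3.3 mol %), toluene/H2O 10:1, 105 °C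
Reagents that add atoms: none
Why: Hayashi–Miyaura rhodium-catalysed asymmetric 1,4-addition; the alkenylrhodium–(R)-BINAP species inserts one face of the enoate and sets the isopropenyl centre as 4R, the same facial sense by which (S)-BINAP gives (S)-3-substituted cyclohexanones.

Step 2
Reactants: 3 (4R)-4-(prop-1-en-2-yl)oxan-2-one
Product: 4 (4R)-4-(prop-1-en-2-yl)oxan-2-ol (lactol, both anomers)
Conditions: i-Bu2AlH (1.05 equiv), CH2Cl2, −78 °C; aq. Rochelle salt
Reagents that add atoms: none
Why: Partial lactone reduction stops at the aluminium hemiacetal at −78 °C, so the two arms of the stereocentre stay differentiated (aldehyde level versus alcohol level).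

Step 3
Reactants: 5 4-bromobut-1-yne
Product: 7 5-bromopent-2-yn-1-ol, via lithium acetylide 6 (not isolated)
Conditions: n-BuLi (1.0 equiv), THF, −78 °C; (CH2O)n, −78 to 0 °C; H2O
Reagents that add atoms: formaldehyde (as paraformaldehyde), C=O
Why: Deprotonation of the terminal alkyne at −78 °C outruns attack on the primary bromide, and the acetylide adds to formaldehyde (carbonyl alkynylation) to give the propargylic alcohol.

Step 4
Reactants: 7 5-bromopent-2-yn-1-ol
Product: 8 (2E)-5-bromo-2-(tributylstannyl)pent-2-en-1-ol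
Conditions: Bu3SnH (1.1 equiv), PdCl2(PPh3)2 (2 mol %), THF, 0 °C to rt
Reagents that add atoms: tributyltin hydride, CCCC[SnH](CCCC)CCCC
Why: Palladium-catalysed hydrostannation is a syn H–Sn addition that puts tin on the alkyne carbon next to the CH2OH group, so H and Sn are cis and the E-stannane results (minor distal regioisomer removed by chromatography).

Step 5
Reactants: 8 (2E)-5-bromo-2-(tributylstannyl)pent-2-en-1-ol
Product: 9 (2E)-5-bromo-2-iodopent-2-en-1-ol
Conditions: I2 (1.05 equiv), CH2Cl2, 0 °C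
Reagents that add atoms: iodine, II
Why: Iododestannylation (electrophilic ipso-substitution) replaces tin by iodine with retention, fixing the alkene geometry that later becomes the E ring alkene.

Step 6
Reactants: 9 (2E)-5-bromo-2-iodopent-2-en-1-ol; 10 (2R)-2-methylbutanoic acid
Product: 11 (2E)-5-bromo-2-iodopent-2-en-1-yl (2R)-2-methylbutanoate
Conditions: DCC (1.1 equiv), DMAP (5 mol %), CH2Cl2, 0 °C to rt
Reagents that add atoms: none
Why: Steglich esterification forms the side-chain C–O bond under neutral conditions that do not epimerise the α-stereocentre of the acid.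

Step 7
Reactants: 11 (2E)-5-bromo-2-iodopent-2-en-1-yl (2R)-2-methylbutanoate; 12 methyl (triphenyl-λ5-phosphanylidene)acetate
Product: 14 methyl (5E)-6-iodo-7-{[(2R)-2-methylbutanoyl]oxy}-2-(triphenyl-λ5-phosphanylidene)hept-5-enoate, via phosphonium bromide 13 (not isolated)
Conditions: NaI (10 mol %), MeCN, 80 °C, 36 h; then 1 M aq. NaOH, CH2Cl2, 0 °C, 5 min
Reagents that add atoms: none
Why: SN2 C-alkylation of the ester-stabilised ylide by the primary bromide gives a phosphonium salt, which brief cold base deprotonates to the α-substituted ylide; the weakly basic ylide causes no E2 and leaves the vinyl iodide alone.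

Step 8
Reactants: 4 (4R)-4-(prop-1-en-2-yl)oxan-2-ol; 14 methyl (5E)-6-iodo-7-{[(2R)-2-methylbutanoyl]oxy}-2-(triphenyl-λ5-phosphanylidene)hept-5-enoate
Product: 16 methyl (2E,5S)-7-hydroxy-2-[(3E)-4-iodo-5-{[(2R)-2-methylbutanoyl]oxy}pent-3-en-1-yl]-5-(prop-1-en-2-yl)hept-2-enoate, via hydroxy aldehyde 15 (not isolated)
Conditions: PhCO2H (10 mol %), toluene, 95 °C, 24 h
Reagents that add atoms: none
Why: Wittig olefination of the ring-opened aldehyde tautomer by the α-branched stabilised ylide is thermodynamically controlled and gives the E trisubstituted enoate (ester trans to the chain), releasing the primary alcohol.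

Step 9
Reactants: 16 methyl (2E,5S)-7-hydroxy-2-[(3E)-4-iodo-5-{[(2R)-2-methylbutanoyl]oxy}pent-3-en-1-yl]-5-(prop-1-en-2-yl)hept-2-enoate
Product: 17 methyl (2E,5S)-2-[(3E)-4-iodo-5-{[(2R)-2-methylbutanoyl]oxy}pent-3-en-1-yl]-7-oxo-5-(prop-1-en-2-yl)hept-2-enoate
Conditions: Dess–Martin periodinane (1.3 equiv), CH2Cl2, 0 °C to rt
Reagents that add atoms: none
Why: Dess–Martin oxidation takes the primary alcohol to the aldehyde under neutral conditions that spare the vinyl iodide, the esters and the alkenes.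

Step 10
Reactants: 17 methyl (2E,5S)-2-[(3E)-4-iodo-5-{[(2R)-2-methylbutanoyl]oxy}pent-3-en-1-yl]-7-oxo-5-(prop-1-en-2-yl)hept-2-enoate
Product: 18 methyl (1E,4S,6R,7E)-6-hydroxy-7-({[(2R)-2-methylbutanoyl]oxy}methyl)-4-(prop-1-en-2-yl)cyclodeca-1,7-diene-1-carboxylate
Conditions: CrCl2 (6 equiv), (S)-4-isopropyl-2-[2-(methanesulfonamido)phenyl]-4,5-dihydro-1,3-oxazole (6.6 equiv), Et3N (6.6 equiv), NiCl2 (5 mol %), THF/MeCN, rt, 17 added over 12 h (final 2 mM); aq. potassium serinate
Reagents that add atoms: none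
Why: Proposed new method: a ligand-controlled nickel/chromium (Nozaki–Hiyama–Kishi) closure of a ten-membered (E)-cycloalkenol, in which zerovalent nickel inserts into the C–I bond with retention, the alkenyl group passes to trivalent chromium held by the chiral sulfonamide–oxazoline and adds through a closed Cr–O=C transition state to one aldehyde face to set C-6 as R, with the strong Cr–O bond and high dilution paying for medium-ring strain; the closest known reactions are Kishi's intermolecular asymmetric Ni/Cr couplings and achiral Ni/Cr macrocyclisations.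

Step 11
Reactants: 18 methyl (1E,4S,6R,7E)-6-hydroxy-7-({[(2R)-2-methylbutanoyl]oxy}methyl)-4-(prop-1-en-2-yl)cyclodeca-1,7-diene-1-carboxylate
Product: 19 methyl (1R,2R,4S,6E,10R)-2-hydroxy-1-({[(2R)-2-methylbutanoyl]oxy}methyl)-4-(prop-1-en-2-yl)-11-oxabicyclo[8.1.0]undec-6-ene-7-carboxylate
Conditions: Ti(OiPr)4 (0.3 equiv), D-(−)-DIPT (0.36 equiv), t-BuOOH (1.5 equiv), 4 Å MS, CH2Cl2, −20 °C
Reagents that add atoms: tert-butyl hydroperoxide, CC(C)(C)OO
Why: Sharpless asymmetric epoxidation in its matched kinetic-resolution manifold: the (6R)-carbinol bound to the titanium–D-tartrate complex receives oxygen on the face that gives the erythro epoxy alcohol, setting both oxirane carbons by reagent control, while the isopropenyl and enoate alkenes (no allylic hydroxyl) are untouched and any (6S)-epimer reacts far more slowly.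

Step 12
Reactants: 19 methyl (1R,2R,4S,6E,10R)-2-hydroxy-1-({[(2R)-2-methylbutanoyl]oxy}methyl)-4-(prop-1-en-2-yl)-11-oxabicyclo[8.1.0]undec-6-ene-7-carboxylate
Product: 20 methyl (1S,2S,4S,6E,10R)-2-(acetyloxy)-1-({[(2R)-2-methylbutanoyl]oxy}methyl)-4-(prop-1-en-2-yl)-11-oxabicyclo[8.1.0]undec-6-ene-7-carboxylate
Conditions: PPh3 (2 equiv), DIAD (2 equiv), AcOH (2 equiv), toluene, 0 °C to rt
Reagents that add atoms: acetic acid, CC(=O)O
Why: Mitsunobu reaction: acetate displaces the alkoxyphosphonium group in an SN2 step with inversion at C-2, turning the erythro alcohol into the threo (2S) acetate of the target (the C-1 descriptor changes from R to S only because the CIP ranking changes).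

**Compound list**
1 | 5,6-dihydro-2H-pyran-2-one | O=C1C=CCCO1 | starting material
2 | potassium trifluoro(prop-1-en-2-yl)borate | [K+].C=C(C)[B-](F)(F)F | starting material
3 | (4R)-4-(prop-1-en-2-yl)oxan-2-one | C=C(C)[C@H]1CC(=O)OCC1 | intermediate
4 | (4R)-4-(prop-1-en-2-yl)oxan-2-ol | C=C(C)[C@H]1CC(O)OCC1 | intermediate
5 | 4-bromobut-1-yne | C#CCCBr | starting material
6 | lithium 4-bromobut-1-yn-1-ide | [Li]C#CCCBr | intermediate
7 | 5-bromopent-2-yn-1-ol | OCC#CCCBr | intermediate
8 | (2E)-5-bromo-2-(tributylstannyl)pent-2-en-1-ol | BrCC/C=C(/[Sn](CCCC)(CCCC)CCCC)CO | intermediate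
9 | (2E)-5-bromo-2-iodopent-2-en-1-ol | BrCC/C=C(/I)CO | intermediate
10 | (2R)-2-methylbutanoic acid | OC(=O)[C@H](C)CC | starting material
11 | (2E)-5-bromo-2-iodopent-2-en-1-yl (2R)-2-methylbutanoate | BrCC/C=C(/I)COC(=O)[C@H](C)CC | intermediate
12 | methyl (triphenyl-λ5-phosphanylidene)acetate | COC(=O)C=P(c1ccccc1)(c1ccccc1)c1ccccc1 | starting material
13 | [(5E)-6-iodo-1-methoxy-7-{[(2R)-2-methylbutanoyl]oxy}-1-oxohept-5-en-2-yl](triphenyl)phosphonium bromide | COC(=O)C(CC/C=C(/I)COC(=O)[C@H](C)CC)[P+](c1ccccc1)(c1ccccc1)c1ccccc1.[Br-] | intermediate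
14 | methyl (5E)-6-iodo-7-{[(2R)-2-methylbutanoyl]oxy}-2-(triphenyl-λ5-phosphanylidene)hept-5-enoate | COC(=O)C(CC/C=C(/I)COC(=O)[C@H](C)CC)=P(c1ccccc1)(c1ccccc1)c1ccccc1 | intermediate
15 | (3R)-5-hydroxy-3-(prop-1-en-2-yl)pentanal | C=C(C)[C@H](CCO)CC=O | intermediate
16 | methyl (2E,5S)-7-hydroxy-2-[(3E)-4-iodo-5-{[(2R)-2-methylbutanoyl]oxy}pent-3-en-1-yl]-5-(prop-1-en-2-yl)hept-2-enoate | C=C(C)[C@H](CCO)C/C=C(/C(=O)OC)CC/C=C(/I)COC(=O)[C@H](C)CC | intermediate
17 | methyl (2E,5S)-2-[(3E)-4-iodo-5-{[(2R)-2-methylbutanoyl]oxy}pent-3-en-1-yl]-7-oxo-5-(prop-1-en-2-yl)hept-2-enoate | C=C(C)[C@H](CC=O)C/C=C(/C(=O)OC)CC/C=C(/I)COC(=O)[C@H](C)CC | intermediate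
18 | methyl (1E,4S,6R,7E)-6-hydroxy-7-({[(2R)-2-methylbutanoyl]oxy}methyl)-4-(prop-1-en-2-yl)cyclodeca-1,7-diene-1-carboxylate | C=C(C)[C@H]1C/C=C(/C(=O)OC)CC/C=C(COC(=O)[C@H](C)CC)/[C@H](O)C1 | intermediate
19 | methyl (1R,2R,4S,6E,10R)-2-hydroxy-1-({[(2R)-2-methylbutanoyl]oxy}methyl)-4-(prop-1-en-2-yl)-11-oxabicyclo[8.1.0]undec-6-ene-7-carboxylate | C=C(C)[C@H]1C/C=C(/C(=O)OC)CC[C@H]2O[C@]2(COC(=O)[C@H](C)CC)[C@H](O)C1 | intermediate
20 | methyl (1S,2S,4S,6E,10R)-2-(acetyloxy)-1-({[(2R)-2-methylbutanoyl]oxy}methyl)-4-(prop-1-en-2-yl)-11-oxabicyclo[8.1.0]undec-6-ene-7-carboxylate | C=C(C)[C@H]1C/C=C(/C(=O)OC)CC[C@H]2O[C@]2(COC(=O)[C@H](C)CC)[C@@H](OC(C)=O)C1 | target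

**Step count and risks**
Total step count: 12. Longest linear sequence: 10 steps (steps 3 to 12, from 4-bromobut-1-yne).

Most likely to fail:

1. Step 10 (the proposed new step). The risks are strain in closing the ten-membered ring, β-elimination of the allylic carboxylate from the alkenylchromium, and low or reversed ligand control at C-6; the sense of induction of this ligand is not established for such a ring. The fallback uses known chemistry, sets out from 17 and comes back at 18. The ring is closed with achiral CrCl2/NiCl2 in DMSO/THF at 2 mM, which gives 18 mixed with its C-6 epimer methyl (1E,4S,6S,7E)-6-hydroxy-7-({[(2R)-2-methylbutanoyl]oxy}methyl)-4-(prop-1-en-2-yl)cyclodeca-1,7-diene-1-carboxylate F1. The mixture is oxidised with Dess–Martin periodinane to the single enone methyl (1E,4S,7E)-7-({[(2R)-2-methylbutanoyl]oxy}methyl)-6-oxo-4-(prop-1-en-2-yl)cyclodeca-1,7-diene-1-carboxylate F2. F2 is reduced with (S)-Me-CBS oxazaborolidine and catecholborane in toluene at −78 °C, the alkenyl group acting as the large substituent, to give 18.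

2. Step 12. The carbinol is secondary, sits next to a fully substituted oxirane carbon and lies in a medium ring, so the SN2 step may be slow. The fallback sets out from 19 and comes back at 20. MsCl/Et3N in CH2Cl2 at 0 °C gives methyl (1S,2R,4S,6E,10R)-2-[(methanesulfonyl)oxy]-1-({[(2R)-2-methylbutanoyl]oxy}methyl)-4-(prop-1-en-2-yl)-11-oxabicyclo[8.1.0]undec-6-ene-7-carboxylate F3. F3 is then displaced with inversion by CsOAc/18-crown-6 in toluene at 80 °C to give 20.

3. Step 7. A stabilised ylide reacts sluggishly with an unactivated primary bromide. The fallback sets out from 11 and comes back at 16, bypassing 14. The sodium salt of trimethyl phosphonoacetate (NaH, DMF, 50 °C) is alkylated with 11 to give methyl (5E)-2-(dimethoxyphosphoryl)-6-iodo-7-{[(2R)-2-methylbutanoyl]oxy}hept-5-enoate F4. A Masamune–Roush Horner–Wadsworth–Emmons reaction of F4 with lactol 4 (LiCl, DBU, MeCN, rt) gives 16 after removal of the minor Z isomer.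

Further compounds
F1 | step 10 | methyl (1E,4S,6S,7E)-6-hydroxy-7-({[(2R)-2-methylbutanoyl]oxy}methyl)-4-(prop-1-en-2-yl)cyclodeca-1,7-diene-1-carboxylate | C=C(C)[C@H]1C/C=C(/C(=O)OC)CC/C=C(COC(=O)[C@H](C)CC)/[C@@H](O)C1
F2 | step 10 | methyl (1E,4S,7E)-7-({[(2R)-2-methylbutanoyl]oxy}methyl)-6-oxo-4-(prop-1-en-2-yl)cyclodeca-1,7-diene-1-carboxylate | C=C(C)[C@H]1C/C=C(/C(=O)OC)CC/C=C(COC(=O)[C@H](C)CC)/C(=O)C1
F3 | step 12 | methyl (1S,2R,4S,6E,10R)-2-[(methanesulfonyl)oxy]-1-({[(2R)-2-methylbutanoyl]oxy}methyl)-4-(prop-1-en-2-yl)-11-oxabicyclo[8.1.0]undec-6-ene-7-carboxylate | C=C(C)[C@H]1C/C=C(/C(=O)OC)CC[C@H]2O[C@]2(COC(=O)[C@H](C)CC)[C@H](OS(C)(=O)=O)C1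
F4 | step 7 | methyl (5E)-2-(dimethoxyphosphoryl)-6-iodo-7-{[(2R)-2-methylbutanoyl]oxy}hept-5-enoate | COC(=O)C(CC/C=C(/I)COC(=O)[C@H](C)CC)P(=O)(OC)OC
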